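I counted the reagent first.

in all of them: starting material 0.039 M; time 6.0 min
- Sunday's: reagent 0.120 M
- Friday's: reagent 0.0470 M

    starting material + reagent + released group → target + 2 released group (k1 = 38.9 M⁻² s⁻¹)
    starting material + reagent → target + released group (k2 = 0.00566 M⁻¹ s⁻¹)
    reagent + target → over-reaction product (k3 = 0.0596 M⁻¹ s⁻¹)
    target ⇌ isomer of the product (K4 = 0.350, k4 = 0.00133 s⁻¹)

* which of the two there is more of at the end, Sunday's (over-reaction product / target)
* which of the two there is more of at the end, Friday's (over-reaction product / target)
* amount of target at the end, in percent of the starting material charged, Sunday's
* amount of target at the end, in percent of the starting material charged, Friday's

Each target costs one reagent, and each over-reaction product costs two. On Friday's flask the spare is 20.5%: the reagent charged beyond one equivalent, as a fraction of the starting material charged. With the starting material at zero, Friday's over-reaction product stays within the spare, so target and isomer of the product together keep at least 79.5%. Step 4 runs net towards the isomer of the product while the isomer stands below 0.350 of the target. The two together cannot pass the whole charge, so the isomer stays within 25.9% of it. With the starting material at zero, Friday's target therefore keeps at least 53.6%. That was my bound from below.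

From above, I began with the whole charge. Then I supposed Friday's target born at 3.00 min and let step 4 relax it, with a relaxation half-life of 2.25 min. That lowered my rough ceiling to 84.4%.

Sunday's spare is 208%, more than the whole charge, so on Sunday's flask the balance gives no floor. Taking the full reagent charge and forward isomerisation from the first moment, I got a floor of 4.72%. I could not lower Sunday's ceiling by hand.

The forecast put over-reaction product ahead on Sunday's with 25% target, and target ahead on Friday's with 71% target. Its words for Friday's were “starve the over-reaction”. Its Friday figure lay inside my bracket, and its Sunday figure lay above my floor.

The simulation gave Sunday's 24.2% target against 65.3% over-reaction product. Friday's gave 69.0% target against 12.3%, less than its spare, with 2.33% starting material left. A neighbour of Friday's, charged with 0.019 M of reagent, has 0.487 equiv and a spare of −51.3%. The negative sign makes reagent the limiting reagent. In that neighbour, target stays within 48.7%, and at least 51.3% of the starting material remains. That neighbour ended with 36.5% target and 55.0% starting material.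

The constants used here belong to no real substance; the result is computed.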